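**Retrosynthetic overview**
1. Target 13 ⇒ (E)-chalcone 12: ring C is closed last by a catalytic asymmetric 6-endo oxa-Michael addition (chalcone-isomerase-type) that sets C2 as S and decides which ortho-hydroxyl closes.
2. 12 ⇒ aryl methyl ketone 9 + benzaldehyde 10 (Claisen–Schmidt).
3. 9 ⇒ pyrone 4 + 3-prenylphloroacetophenone 7, joined pyrone-C3 to aryl-C by a dehydrogenative, phenol-coupling-type C–C bond formation through iodonium ylide 8.
4. 4 ⇒ linear triketide 3 (lactonisation) ⇒ 1 + 2; 7 ⇒ 5 + 6.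
5. Ring order: α-pyrone ring (step 1), ring A bought ready-made in 5, ring C (step 5).

The sense of induction of the Ni(acac)2/L* catalyst in step 5 (L* = bis(N-oxide) of 1,3-bis[2-(2,6-diisopropylphenylcarbamoyl)piperidin-1-yl]propane, from enantiopure L- or D-pipecolic acid) is checked in a pilot run by CD (2S: positive band near 330 nm, negative near 290 nm).

In 12, "2'-OH" is the hydroxyl between the enone-bearing and prenyl-bearing ring carbons, and "6'-OH" is the hydroxyl between the enone-bearing and pyrone-bearing ring carbons.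

**Step 1**
Reactants: 1 methyl 3-oxopentanoate; 2 N-methoxy-N-methylpropanamide
Product: 4 6-ethyl-4-hydroxy-5-methyl-2H-pyran-2-one, via methyl 4-methyl-3,5-dioxoheptanoate 3 (not isolated)
Conditions: NaH, THF, 0 °C; n-BuLi, 0 °C; add 2, −78 → 0 °C; 1 M HCl; then DBU, PhMe, 110 °C
Reagents that add atoms: none
Why: Claisen acylation of the Weiler dianion of 1 at its γ-carbon by the Weinreb amide gives the 3,5-diketo ester 3, whose C5 enol oxygen then lactonises onto the ester (triketide lactonisation, the ring closure by which a polyketide synthase releases such pyrones); no stereocentre is formed.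

**Step 2**
Reactants: 5 1-(2,4,6-trihydroxyphenyl)ethanone; 6 1-bromo-3-methylbut-2-ene
Product: 7 1-[2,4,6-trihydroxy-3-(3-methylbut-2-en-1-yl)phenyl]ethanone
Conditions: 10% aq. KOH, 0 °C → rt
Reagents that add atoms: none
Why: C-alkylation of the ambident phloroacetophenone phenoxide in water (phenoxide C-prenylation) gives a single mono-prenyl isomer because C3 and C5 are equivalent; the di-prenyl by-product is removed by chromatography and no stereocentre is formed.

**Step 3**
Reactants: 4 6-ethyl-4-hydroxy-5-methyl-2H-pyran-2-one; 7 1-[2,4,6-trihydroxy-3-(3-methylbut-2-en-1-yl)phenyl]ethanone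
Product: 9 3-[3-acetyl-2,4,6-trihydroxy-5-(3-methylbut-2-en-1-yl)phenyl]-6-ethyl-4-hydroxy-5-methyl-2H-pyran-2-one, via iodonium ylide 6-ethyl-5-methyl-3-(phenyl-λ3-iodanylidene)pyran-2,4-dione 8 (not isolated)
Conditions: PhI(OAc)2 (1.0 equiv), CH2Cl2, 0 °C → rt; then 7, (CF3)2CHOH, 0 °C → rt
Reagents that add atoms: none
Why: Proposed new method: PhI(OAc)2 converts 4 into ylide 8, an umpoled (electrophilic) pyrone C3, and in (CF3)2CHOH the protonated ylide is attacked by the enol-like C5 of 7 (its only free ring carbon) to give a triorgano-λ3-iodane that collapses by ligand coupling with loss of PhI and re-aromatises, a net dehydrogenative phenol–pyrone coupling; the closest known reaction types are the metal-free α-arylation of β-dicarbonyls by λ3-iodane ligand coupling and the acid-promoted C-arylation of 1,3-dicarbonyl iodonium ylides by indoles and other electron-rich arenes, and no stereocentre is formed.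

**Step 4**
Reactants: 9 3-[3-acetyl-2,4,6-trihydroxy-5-(3-methylbut-2-en-1-yl)phenyl]-6-ethyl-4-hydroxy-5-methyl-2H-pyran-2-one; 10 benzaldehyde
Product: 12 6-ethyl-4-hydroxy-5-methyl-3-{2,4,6-trihydroxy-3-(3-methylbut-2-en-1-yl)-5-[(2E)-3-phenylprop-2-enoyl]phenyl}-2H-pyran-2-one, via β-hydroxy ketone aldol adduct 11 (not isolated)
Conditions: 50% aq. KOH, EtOH, 0 °C → rt, Ar, 48 h; then 1 M HCl to pH 4, 0 °C
Reagents that add atoms: none
Why: Claisen–Schmidt condensation (crossed aldol, then E1cB dehydration to the E-enone); the product stays ring-open as its polyphenoxide (the pyrone is protected as its unreactive anion) and cold acidification releases the open chalcone kinetically, the transient carbinol stereocentre of 11 being lost.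

**Step 5**
Reactants: 12 6-ethyl-4-hydroxy-5-methyl-3-{2,4,6-trihydroxy-3-(3-methylbut-2-en-1-yl)-5-[(2E)-3-phenylprop-2-enoyl]phenyl}-2H-pyran-2-one
Product: 13 6-ethyl-4-hydroxy-3-[(2S)-5,7-dihydroxy-8-(3-methylbut-2-en-1-yl)-4-oxo-2-phenyl-3,4-dihydro-2H-chromen-6-yl]-5-methyl-2H-pyran-2-one
Conditions: Ni(acac)2 (20 mol%), L* (22 mol%, the enantiomer that delivers the 2S flavanone), PhOMe–PhMe, 30 °C; aq. citric acid work-up
Reagents that add atoms: none
Why: Proposed new method: the 2',6'-dihydroxyaryl ketone of 12 is a built-in two-point binding site, and the divalent nickel centre, drawn to the pyrone side by the acidic pyrone hydroxyl (pKa about 5) and the more acidic, buttressed 6'-OH, chelates 6'-O and C=O, so that only the prenyl-flanked 2'-OH is placed for intramolecular oxa-Michael attack on the activated β-carbon (8-prenyl-6-pyronyl regiochemistry) while the C2-symmetric ligand shields one enone face and sets C2 as S; the closest known reaction type is the Ni(acac)2-type/N,N'-dioxide-catalysed asymmetric oxa-Michael cyclisation of α-ester-activated 2'-hydroxychalcones to flavanones, a chalcone isomerase mimic.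

**Compound list**
1 | methyl 3-oxopentanoate | CCC(=O)CC(=O)OC | starting material
2 | N-methoxy-N-methylpropanamide | CCC(=O)N(C)OC | starting material
3 | methyl 4-methyl-3,5-dioxoheptanoate (C4 epimerisable, racemic) | CCC(=O)C(C)C(=O)CC(=O)OC | intermediate
4 | 6-ethyl-4-hydroxy-5-methyl-2H-pyran-2-one | CCc1oc(=O)cc(O)c1C | intermediate
5 | 1-(2,4,6-trihydroxyphenyl)ethanone (phloroacetophenone) | CC(=O)c1c(O)cc(O)cc1O | starting material
6 | 1-bromo-3-methylbut-2-ene (prenyl bromide) | CC(C)=CCBr | starting material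
7 | 1-[2,4,6-trihydroxy-3-(3-methylbut-2-en-1-yl)phenyl]ethanone | CC(=O)c1c(O)cc(O)c(CC=C(C)C)c1O | intermediate
8 | 6-ethyl-5-methyl-3-(phenyl-λ3-iodanylidene)pyran-2,4-dione (iodonium ylide, drawn as zwitterion) | CCc1oc(=O)c([I+]c2ccccc2)c([O-])c1C | intermediate
9 | 3-[3-acetyl-2,4,6-trihydroxy-5-(3-methylbut-2-en-1-yl)phenyl]-6-ethyl-4-hydroxy-5-methyl-2H-pyran-2-one | CCc1oc(=O)c(-c2c(O)c(CC=C(C)C)c(O)c(C(C)=O)c2O)c(O)c1C | intermediate
10 | benzaldehyde | O=Cc1ccccc1 | starting material
11 | 6-ethyl-4-hydroxy-5-methyl-3-[2,4,6-trihydroxy-3-(3-hydroxy-3-phenylpropanoyl)-5-(3-methylbut-2-en-1-yl)phenyl]-2H-pyran-2-one (aldol adduct, racemic carbinol) | CCc1oc(=O)c(-c2c(O)c(CC=C(C)C)c(O)c(C(=O)CC(O)c3ccccc3)c2O)c(O)c1C | intermediate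
12 | 6-ethyl-4-hydroxy-5-methyl-3-{2,4,6-trihydroxy-3-(3-methylbut-2-en-1-yl)-5-[(2E)-3-phenylprop-2-enoyl]phenyl}-2H-pyran-2-one (E-chalcone) | CCc1oc(=O)c(-c2c(O)c(CC=C(C)C)c(O)c(C(=O)/C=C/c3ccccc3)c2O)c(O)c1C | intermediate
13 | 6-ethyl-4-hydroxy-3-[(2S)-5,7-dihydroxy-8-(3-methylbut-2-en-1-yl)-4-oxo-2-phenyl-3,4-dihydro-2H-chromen-6-yl]-5-methyl-2H-pyran-2-one | CCc1oc(=O)c(-c2c(O)c(CC=C(C)C)c3c(c2O)C(=O)C[C@@H](c2ccccc2)O3)c(O)c1C | target

**Totals**
Total steps: 5. Longest linear sequence: 4 steps (5 → 7 → 9 → 12 → 13; the pyrone branch 1 → 4 joins at step 3).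

**Three steps most likely to fail**

Step 5 is the greatest risk. The regiochemistry is argued, not proven: if the 6'-OH closes instead, the 6-prenyl-8-pyronyl isomer forms. The catalyst is untested on this substrate class, the polyphenolic product can hold the metal and slow turnover, and prolonged exposure can erode ee through retro-oxa-Michael opening. The fallback fixes the regiochemistry by protection and sets out from 7, coming back to the route at 13. MOMCl/i-Pr2NEt in CH2Cl2 protects the two less hindered hydroxyls of 7 and leaves the one wedged between acetyl and prenyl chelated, giving 1-[2-hydroxy-4,6-bis(methoxymethoxy)-3-(3-methylbut-2-en-1-yl)phenyl]ethanone F1. Claisen–Schmidt condensation with 10 (KOH, EtOH) gives (E)-1-[2-hydroxy-4,6-bis(methoxymethoxy)-3-(3-methylbut-2-en-1-yl)phenyl]-3-phenylprop-2-en-1-one F2, which has a single free ortho-hydroxyl and can close only to the 8-prenyl flavanone. Oxa-Michael cyclisation with the bifunctional thiourea N-[3,5-bis(trifluoromethyl)phenyl]-N'-(9-deoxy-epi-quinin-9-yl or 9-deoxy-epi-quinidin-9-yl)thiourea (the pseudoenantiomer that sets C2 as S; a known reaction type for simple 2'-hydroxychalcones, upgraded by crystallisation or chiral HPLC if needed) gives (2S)-5,7-bis(methoxymethoxy)-8-(3-methylbut-2-en-1-yl)-2-phenylchroman-4-one F3. 3 M HCl in MeOH at 40 °C gives (2S)-5,7-dihydroxy-8-(3-methylbut-2-en-1-yl)-2-phenylchroman-4-one F4 (glabranin). Its only free aromatic carbon, C6, is then coupled with ylide 8 in (CF3)2CHOH as in step 3 (non-basic, so C2 is not scrambled) to give 13.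

Step 3 is the second risk. The ylide may O-arylate a phenol, rearrange by 1,4-phenyl shift, or attack the prenyl alkene. The fallback uses aryllead chemistry on a protected arene; it sets out from 4 and comes back at 9. Commercial 1,3,5-trimethoxybenzene is plumbated with Pb(OAc)4 to 2,4,6-trimethoxyphenyllead triacetate F5. This arylates 4 at C3 (pyridine, CHCl3, 60 °C; Pinhey arylation) to give 6-ethyl-4-hydroxy-5-methyl-3-(2,4,6-trimethoxyphenyl)-2H-pyran-2-one F6. BBr3 in CH2Cl2 gives 6-ethyl-4-hydroxy-5-methyl-3-(2,4,6-trihydroxyphenyl)-2H-pyran-2-one F7. Friedel–Crafts C-acetylation (Ac2O, BF3·OEt2; the two free ring positions are equivalent) gives 3-(3-acetyl-2,4,6-trihydroxyphenyl)-6-ethyl-4-hydroxy-5-methyl-2H-pyran-2-one F8. C-prenylation at the last free ring carbon with 6 in aqueous KOH, as in step 2, gives 9.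

Step 4 is the third risk. The unprotected polyanion of 9 may enolise poorly, and two days in strong alkali may damage the pyrone. The fallback avoids the hydroxide aldol; it sets out from 9 and comes back at 12. 9 and 10 are condensed with pyrrolidine in EtOH at 60 °C (Kabbe-type amine-mediated condensation and ring closure), giving directly racemic 6-ethyl-4-hydroxy-3-[5,7-dihydroxy-8-(3-methylbut-2-en-1-yl)-4-oxo-2-phenyl-3,4-dihydro-2H-chromen-6-yl]-5-methyl-2H-pyran-2-one F9 together with its regioisomer, racemic 6-ethyl-4-hydroxy-3-[5,7-dihydroxy-6-(3-methylbut-2-en-1-yl)-4-oxo-2-phenyl-3,4-dihydro-2H-chromen-8-yl]-5-methyl-2H-pyran-2-one F10. Both are ring-closed forms of the same chalcone, so the unseparated mixture is opened in cold 10% aqueous KOH for a few minutes and acidified quickly at 0 °C to give 12.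

**Further compounds**
F1 | step 5 | 1-[2-hydroxy-4,6-bis(methoxymethoxy)-3-(3-methylbut-2-en-1-yl)phenyl]ethanone | CC(=O)c1c(O)c(CC=C(C)C)c(OCOC)cc1OCOC
F2 | step 5 | (E)-1-[2-hydroxy-4,6-bis(methoxymethoxy)-3-(3-methylbut-2-en-1-yl)phenyl]-3-phenylprop-2-en-1-one | COCOc1cc(OCOC)c(C(=O)/C=C/c2ccccc2)c(O)c1CC=C(C)C
F3 | step 5 | (2S)-5,7-bis(methoxymethoxy)-8-(3-methylbut-2-en-1-yl)-2-phenylchroman-4-one | CC(C)=CCc1c(OCOC)cc(OCOC)c2c1O[C@H](c1ccccc1)CC2=O
F4 | step 5 | (2S)-5,7-dihydroxy-8-(3-methylbut-2-en-1-yl)-2-phenylchroman-4-one (glabranin) | CC(C)=CCc1c(O)cc(O)c2c1O[C@H](c1ccccc1)CC2=O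
F5 | step 3 | 2,4,6-trimethoxyphenyllead triacetate | COc1cc(OC)c([Pb](OC(C)=O)(OC(C)=O)OC(C)=O)c(OC)c1
F6 | step 3 | 6-ethyl-4-hydroxy-5-methyl-3-(2,4,6-trimethoxyphenyl)-2H-pyran-2-one | CCc1oc(=O)c(-c2c(OC)cc(OC)cc2OC)c(O)c1C
F7 | step 3 | 6-ethyl-4-hydroxy-5-methyl-3-(2,4,6-trihydroxyphenyl)-2H-pyran-2-one | CCc1oc(=O)c(-c2c(O)cc(O)cc2O)c(O)c1C
F8 | step 3 | 3-(3-acetyl-2,4,6-trihydroxyphenyl)-6-ethyl-4-hydroxy-5-methyl-2H-pyran-2-one | CCc1oc(=O)c(-c2c(O)cc(O)c(C(C)=O)c2O)c(O)c1C
F9 | step 4 | racemic 6-ethyl-4-hydroxy-3-[5,7-dihydroxy-8-(3-methylbut-2-en-1-yl)-4-oxo-2-phenyl-3,4-dihydro-2H-chromen-6-yl]-5-methyl-2H-pyran-2-one | CCc1oc(=O)c(-c2c(O)c(CC=C(C)C)c3c(c2O)C(=O)CC(c2ccccc2)O3)c(O)c1C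
F10 | step 4 | racemic 6-ethyl-4-hydroxy-3-[5,7-dihydroxy-6-(3-methylbut-2-en-1-yl)-4-oxo-2-phenyl-3,4-dihydro-2H-chromen-8-yl]-5-methyl-2H-pyran-2-one | CCc1oc(=O)c(-c2c(O)c(CC=C(C)C)c(O)c3c2OC(c2ccccc2)CC3=O)c(O)c1C
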